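**Retrosynthetic overview**
1. Target 18 ⇐ phenol deacetylation ⇐ C8 ketone reduction ⇐ O-acylation at C6 of the ten-membered β-hydroxy ketone 14.
2. Key disconnection: the C6–C7 bond (farnesyl C1–C10) of 14, closed by a zinc-templated copper hydride reductive aldol macrocyclisation of the acyclic keto-aldehyde 11. Hydride goes to C11 (makes the isopropyl group), C6 and C7 are set, and the only ring is formed in this step.
3. 11 ⇐ double oxidation of triol 10 ⇐ B-alkyl Suzuki coupling of diol 5 with vinyl bromide 8 (this places the exocyclic methylene).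
4. 5 ⇐ Red-Al opening of Sharpless epoxide 4 ⇐ carboalumination of pent-1-en-4-yne; 8 ⇐ indium Barbier coupling of 2,3-dibromopropene with prenal.

Assumption: germacrane numbering is used (C4 = methyl carbinol, C6 = ester carbon, C7 = isopropyl carbon, C8 = free secondary carbinol, C10 = exocyclic methylene carbon), and the biosynthetic farnesyl C1–C10 closure is taken to be the C6–C7 bond.

**Step 1**
Reactants: 1 pent-1-en-4-yne
Product: 3 (2E)-3-methylhexa-2,5-dien-1-ol, via alkenylalane 2 (not isolated)
Conditions: Me3Al (2 equiv), Cp2ZrCl2 (0.25 equiv), CH2Cl2, 0 °C → rt; then n-BuLi, (CH2O)n, THF, 0 °C → rt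
Reagents that add atoms: trimethylaluminium C[Al](C)C; formaldehyde (from paraformaldehyde) C=O
Why: Negishi zirconium-catalysed syn-carboalumination of the terminal alkyne puts methyl on the internal carbon (the isolated alkene does not react), and hydroxymethylation of the alkenylalanate with formaldehyde keeps the E geometry.

**Step 2**
Reactants: 3 (2E)-3-methylhexa-2,5-dien-1-ol
Product: 4 [(2R,3R)-3-methyl-3-(prop-2-en-1-yl)oxiran-2-yl]methanol
Conditions: Ti(OiPr)4 (10 mol%), D-(−)-diethyl tartrate (12 mol%), t-BuOOH, 4 Å MS, CH2Cl2, −20 °C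
Reagents that add atoms: tert-butyl hydroperoxide CC(C)(C)OO
Why: Sharpless asymmetric epoxidation with D-(−)-DET gives the (2R,3R)-epoxide of the E-trisubstituted allylic alcohol (the terminal alkene is not an allylic alcohol and is untouched), which fixes the future C4 carbinol carbon.

**Step 3**
Reactants: 4 [(2R,3R)-3-methyl-3-(prop-2-en-1-yl)oxiran-2-yl]methanol
Product: 5 (3R)-3-methylhex-5-ene-1,3-diol
Conditions: Red-Al, THF, 0 °C
Reagents that add atoms: none
Why: Regioselective reductive opening of the 2,3-epoxy alcohol: the aluminate on the primary alkoxide delivers hydride to C2, so the C–O bond at the quaternary carbon is untouched and the tertiary carbinol keeps its configuration (R).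

**Step 4**
Reactants: 6 2,3-dibromoprop-1-ene; 7 3-methylbut-2-enal
Product: 8 rac-2-bromo-6-methylhepta-1,5-dien-4-ol
Conditions: In powder, THF/H2O (1:1), rt
Reagents that add atoms: none
Why: Indium-mediated Barbier 2-bromoallylation adds 1,2 to the enal and avoids the β-bromide elimination typical of 2-bromoallyl zinc or magnesium reagents; the carbinol is left racemic because it is oxidised in step 6.

**Step 5**
Reactants: 5 (3R)-3-methylhex-5-ene-1,3-diol; 8 rac-2-bromo-6-methylhepta-1,5-dien-4-ol
Product: 10 (3R,9RS)-3,11-dimethyl-7-methylidenedodec-10-ene-1,3,9-triol, via B-alkyl-9-BBN 9 (not isolated)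
Conditions: 9-BBN (2.2 equiv), THF, rt; then 8, Pd(dppf)Cl2 (5 mol%), AsPh3, 3 M aq. NaOH, THF/DMF, rt
Reagents that add atoms: none
Why: Anti-Markovnikov hydroboration of the only alkene in 5 (the primary OH is held as a borinate) followed by B-alkyl Suzuki–Miyaura coupling with the 2-bromoalkene forms the C(sp3)–C(sp2) bond that creates the 1,1-disubstituted alkene; no stereocentre is touched.

**Step 6**
Reactants: 10 (3R,9RS)-3,11-dimethyl-7-methylidenedodec-10-ene-1,3,9-triol
Product: 11 (3R)-3-hydroxy-3,11-dimethyl-7-methylidene-9-oxododec-10-enal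
Conditions: DMP (2.4 equiv), CH2Cl2, 0 °C; used crude
Reagents that add atoms: none
Why: Dess–Martin oxidation converts the primary alcohol to the aldehyde and the allylic secondary alcohol to the enone in one operation, while the tertiary alcohol cannot be oxidised; both C9 epimers converge on one compound.

**Step 7**
Reactants: 11 (3R)-3-hydroxy-3,11-dimethyl-7-methylidene-9-oxododec-10-enal
Product: 14 (2R,3R,5R)-3,5-dihydroxy-5-methyl-9-methylidene-2-(propan-2-yl)cyclodecan-1-one, via ethylzinc alkoxide 12 (not isolated), via zinc enolate chelate 13 (not isolated)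
Conditions: Et2Zn (1.0 equiv), toluene, 0 °C; dilute to 2 mM (toluene/THF); [(Ph3P)CuH]6 (0.2 equiv), −20 → 0 °C; pH 7 buffer
Reagents that add atoms: none
Why: Proposed new method: Et2Zn first turns the tertiary OH into an ethylzinc alkoxide (no protic hydrogen remains), Stryker's reagent then reduces the s-cis β,β-dimethyl enone 1,4 (hydride to C11 creates the isopropyl group and a Z-enolate, the aldehyde being inert to stoichiometric copper hydride), the enolate passes from copper to zinc as in the turnover step of copper-catalysed dialkylzinc conjugate additions, and zinc bound at once to the C4 alkoxide, the enolate oxygen and the aldehyde oxygen enforces a bicyclo[3.3.1]-type Zimmerman–Traxler transition state in which the aldehyde substituent must be axial, so the Z-enolate gives the anti aldol with C4–O, C6–O and the C7 isopropyl group all cis on the new ten-membered ring (equilibration of the zinc aldolate leads to the same tridentate chelate); the closest known chemistry is the copper hydride reductive aldol cyclisation to five- to seven-membered rings combined with chelation-controlled aldol addition, here used as the polar equivalent of the cyclase's C1–C10 closure with hydride transfer to C11.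

**Step 8**
Reactants: 14 (2R,3R,5R)-3,5-dihydroxy-5-methyl-9-methylidene-2-(propan-2-yl)cyclodecan-1-one; 15 4-(chlorocarbonyl)phenyl acetate
Product: 16 (1R,2R,9R)-9-hydroxy-9-methyl-5-methylidene-3-oxo-2-(propan-2-yl)cyclodecyl 4-(acetyloxy)benzoate
Conditions: pyridine, DMAP (cat.), CH2Cl2, 0 °C
Reagents that add atoms: none
Why: DMAP-catalysed O-acylation of the only secondary alcohol proceeds with retention at C6 (the tertiary C4–OH is too hindered), and the weak base keeps β-elimination of the β-acyloxy ketone and migration of the β,γ-alkene in check.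

**Step 9**
Reactants: 16 (1R,2R,9R)-9-hydroxy-9-methyl-5-methylidene-3-oxo-2-(propan-2-yl)cyclodecyl 4-(acetyloxy)benzoate
Product: 17 (1R,2S,3S,9R)-3,9-dihydroxy-9-methyl-5-methylidene-2-(propan-2-yl)cyclodecyl 4-(acetyloxy)benzoate
Conditions: (R)-Me-CBS (20 mol%), catecholborane (1.5 equiv), toluene, −78 °C; pH 7 buffer
Reagents that add atoms: none
Why: Corey–Bakshi–Shibata reduction (the branched C7 side as the large group, (R)-catalyst) gives the 8S carbinol and is matched with the Felkin–Anh preference for hydride attack anti to the isopropyl group, so the new OH is cis to the isopropyl group and to C6–O; catecholborane does not hydroborate the alkene at −78 °C, and the borate product does not promote acyl migration.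

**Step 10**
Reactants: 17 (1R,2S,3S,9R)-3,9-dihydroxy-9-methyl-5-methylidene-2-(propan-2-yl)cyclodecyl 4-(acetyloxy)benzoate
Product: 18 (1R,2S,3S,9R)-3,9-dihydroxy-9-methyl-5-methylidene-2-(propan-2-yl)cyclodecyl 4-hydroxybenzoate (CNP0293401.1)
Conditions: NH3 (7 M in MeOH), 0 °C
Reagents that add atoms: none
Why: Chemoselective aminolysis of the phenolic acetate, a far better acyl donor than the hindered secondary alkyl benzoate, frees the phenol under conditions too mild for 1,3-acyl migration.

**Compound list**
1 | pent-1-en-4-yne | C#CCC=C | starting material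
2 | (E)-dimethyl(2-methylpenta-1,4-dien-1-yl)alane | C[Al](C)/C=C(\C)CC=C | intermediate
3 | (2E)-3-methylhexa-2,5-dien-1-ol | OC/C=C(\C)CC=C | intermediate
4 | [(2R,3R)-3-methyl-3-(prop-2-en-1-yl)oxiran-2-yl]methanol | OC[C@H]1O[C@]1(C)CC=C | intermediate
5 | (3R)-3-methylhex-5-ene-1,3-diol | OCC[C@](C)(O)CC=C | intermediate
6 | 2,3-dibromoprop-1-ene | C=C(Br)CBr | starting material
7 | 3-methylbut-2-enal | CC(C)=CC=O | starting material
8 | rac-2-bromo-6-methylhepta-1,5-dien-4-ol | C=C(Br)CC(O)C=C(C)C | intermediate
9 | 9-{(4R)-4-hydroxy-4-methyl-6-[(9-borabicyclo[3.3.1]nonan-9-yl)oxy]hexyl}-9-borabicyclo[3.3.1]nonane | O(CC[C@](C)(O)CCCB1C2CCCC1CCC2)B1C2CCCC1CCC2 | intermediate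
10 | (3R,9RS)-3,11-dimethyl-7-methylidenedodec-10-ene-1,3,9-triol (C9 epimers) | OCC[C@](C)(O)CCCC(=C)CC(O)C=C(C)C | intermediate
11 | (3R)-3-hydroxy-3,11-dimethyl-7-methylidene-9-oxododec-10-enal | O=CC[C@](C)(O)CCCC(=C)CC(=O)C=C(C)C | intermediate
12 | ethylzinc (3R)-alkoxide of 11 | CC[Zn]O[C@@](C)(CC=O)CCCC(=C)CC(=O)C=C(C)C | intermediate
13 | zinc chelate of the C3 alkoxide and the (Z)-C9 enolate (after hydride addition to C11) | O=CC[C@@]1(C)CCCC(=C)C/C(=C/C(C)C)O[Zn]O1 | intermediate
14 | (2R,3R,5R)-3,5-dihydroxy-5-methyl-9-methylidene-2-(propan-2-yl)cyclodecan-1-one | C=C1CCC[C@@](C)(O)C[C@@H](O)[C@@H](C(C)C)C(=O)C1 | intermediate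
15 | 4-(chlorocarbonyl)phenyl acetate (4-acetoxybenzoyl chloride) | CC(=O)Oc1ccc(cc1)C(Cl)=O | starting material
16 | (1R,2R,9R)-9-hydroxy-9-methyl-5-methylidene-3-oxo-2-(propan-2-yl)cyclodecyl 4-(acetyloxy)benzoate | C=C1CCC[C@@](C)(O)C[C@@H](OC(=O)c2ccc(OC(C)=O)cc2)[C@@H](C(C)C)C(=O)C1 | intermediate
17 | (1R,2S,3S,9R)-3,9-dihydroxy-9-methyl-5-methylidene-2-(propan-2-yl)cyclodecyl 4-(acetyloxy)benzoate | C=C1CCC[C@@](C)(O)C[C@@H](OC(=O)c2ccc(OC(C)=O)cc2)[C@@H](C(C)C)[C@@H](O)C1 | intermediate
18 | (1R,2S,3S,9R)-3,9-dihydroxy-9-methyl-5-methylidene-2-(propan-2-yl)cyclodecyl 4-hydroxybenzoate | C=C1CCC[C@@](C)(O)C[C@@H](OC(=O)c2ccc(O)cc2)[C@@H](C(C)C)[C@@H](O)C1 | target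

**Step count and risks**
Total steps: 10. Longest linear sequence: 9 (steps 1, 2, 3, 5, 6, 7, 8, 9, 10); step 4 is the convergent branch.

The three steps most likely to fail:

Step 7 (macrocyclisation). A ten-membered ring from a one-pot reduction/aldol is unprecedented. Copper hydride may reduce the aldehyde, a zinc hydride may form, oligomers may win over ring closure, and the diastereoselectivity rests on the chelate model alone. The fallback separates reduction from C–C bond formation. It sets out from 11: reductive silylation with Stryker's reagent and TMSCl gives the (Z)-trimethylsilyl enol ether F1. Slow addition of F1 to Me2AlCl in CH2Cl2 at −78 °C (final 2 mM) converts the tertiary alcohol into a chloro(methyl)aluminium alkoxide that chelates the aldehyde and triggers an aluminium-templated Mukaiyama macro-aldol. Aqueous work-up brings the route back at 14.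

Step 6 (double oxidation). Keto-aldehyde 11 combines a β-hydroxy aldehyde with a β,γ-unsaturated ketone that can slip into conjugation under the acetic acid released by DMP. The fallback makes the two carbonyls one after the other under neutral conditions. It sets out from 10: MnO2 in CH2Cl2 oxidises only the allylic alcohol to the enone diol F2, and TEMPO/PhI(OAc)2 then oxidises the primary alcohol just before the cyclisation. It comes back at 11.

Step 9 (ketone reduction). The hindered ring ketone may react slowly with the CBS catalyst, or the ring conformation may override reagent control and give the C8 epimer. The fallback accepts substrate control and corrects the centre afterwards. It sets out from 16: NaBH4/CeCl3 in MeOH at −78 °C gives the C8-epimeric alcohol F3. A Mitsunobu reaction with chloroacetic acid (PPh3, DIAD) inverts C8 to the chloroacetate F4. NH3 in MeOH then removes the chloroacetate and the phenolic acetate together, and the route comes back at 18.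

**Further compounds**
F1 | step 7 | (3R,9Z)-3-hydroxy-3,11-dimethyl-7-methylidene-9-[(trimethylsilyl)oxy]dodec-9-enal | O=CC[C@](C)(O)CCCC(=C)C/C(O[Si](C)(C)C)=C/C(C)C
F2 | step 6 | (10R)-10,12-dihydroxy-2,10-dimethyl-6-methylidenedodec-2-en-4-one | OCC[C@](C)(O)CCCC(=C)CC(=O)C=C(C)C
F3 | step 9 | (1R,2S,3R,9R)-3,9-dihydroxy-9-methyl-5-methylidene-2-(propan-2-yl)cyclodecyl 4-(acetyloxy)benzoate | C=C1CCC[C@@](C)(O)C[C@@H](OC(=O)c2ccc(OC(C)=O)cc2)[C@@H](C(C)C)[C@H](O)C1
F4 | step 9 | (1R,2S,3S,9R)-3-[(chloroacetyl)oxy]-9-hydroxy-9-methyl-5-methylidene-2-(propan-2-yl)cyclodecyl 4-(acetyloxy)benzoate | C=C1CCC[C@@](C)(O)C[C@@H](OC(=O)c2ccc(OC(C)=O)cc2)[C@@H](C(C)C)[C@@H](OC(=O)CCl)C1
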